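The two identical (E)-4-hydroxycinnamoyl esters sit on the trans-vicinal oxygens O4 and O5 of the quinic acid cyclohexane ring; the C3 and C1 hydroxyls are free. Each ester is cut at the bond between aryl carbon C1' and the olefinic β-carbon, which leads back to a quinate 4,5-bis-acrylate and 4-iodophenol. One twofold Heck arylation then makes both aryl–Cβ bonds and sets both E olefins in a single operation, with the phenols unprotected. The precursor is methyl quinate with O3 silylated (TBS), O4 and O5 acryloylated and the tertiary C1 hydroxyl free. It comes from (−)-quinic acid through the 1,5-lactone, which masks O5 while O3 is silylated.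

Key step: step 5

Remark on the chemistry: quinic acid numbering is used throughout (C1 bears the carboxyl and a hydroxyl; O3 is cis to O4; O5 is trans to O4 and cis to the carboxyl). No step breaks a bond to a ring stereocentre, so all four are carried unchanged from 1. TBS = tert-butyldimethylsilyl.

Step 1
Reactants: 1 (−)-quinic acid
Product: 2 quinide (quinic acid 1,5-lactone)
Conditions: Amberlyst 15 (H+ form), DMF–toluene, reflux, Dean–Stark
Reagents that add atoms: none
Why: Acid-catalysed intramolecular Fischer esterification (γ-lactonisation) should give only the 1,5-lactone, because O5 is the one ring oxygen on the same face as the carboxyl and reaches it in the ring-flipped chair, while azeotropic removal of water drives the equilibrium.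

Step 2
Reactants: 2 quinide
Product: 3 3-O-(tert-butyldimethylsilyl)quinide
Conditions: TBSCl (1.1 equiv), imidazole (2.5 equiv), DMF, 0 °C → rt
Reagents that add atoms: tert-butyldimethylsilyl chloride, CC(C)(C)[Si](C)(C)Cl
Why: Regioselective O-silylation under Corey conditions should occur at O3, the only equatorial and unhindered secondary hydroxyl of the bicyclic lactone, since the C4 hydroxyl is axial beneath the lactone bridge and the C1 hydroxyl is tertiary.

Step 3
Reactants: 3 3-O-(tert-butyldimethylsilyl)quinide
Product: 4 methyl 3-O-(tert-butyldimethylsilyl)quinate
Conditions: NaOMe (0.2 equiv), MeOH, 0 °C; AcOH quench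
Reagents that add atoms: methanol, CO
Why: Base-catalysed transesterification (Zemplén-type methanolysis) of the strained bicyclic γ-lactone in methanol as solvent should open it by acyl–oxygen cleavage, so C5 keeps its configuration, and catalytic base, low temperature, short contact and an acidic quench are chosen to keep the silyl group from moving from O3 to the cis-neighbouring O4.

Step 4
Reactants: 4 methyl 3-O-(tert-butyldimethylsilyl)quinate; 5 acryloyl chloride
Product: 7 methyl 4,5-di-O-acryloyl-3-O-(tert-butyldimethylsilyl)quinate, via methyl 5-O-acryloyl-3-O-TBS-quinate 6 (not isolated)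
Conditions: 5 (2.4 equiv), Et3N (3 equiv), DMAP (5 mol%), BHT (trace), CH2Cl2, −20 → 0 °C
Reagents that add atoms: none
Why: Twofold O-acylation by an acid chloride (DMAP-assisted nucleophilic acyl substitution) should esterify the equatorial secondary hydroxyls, O5 first and then the more crowded O4, with the small acryloyl group, while the tertiary C1 hydroxyl, axial and 1,3-diaxial to the bulky silyloxy group, is spared at low temperature with a limited excess of 5, and BHT suppresses radical polymerisation.

Step 5
Reactants: 7 methyl 4,5-di-O-acryloyl-3-O-(tert-butyldimethylsilyl)quinate; 8 4-iodophenol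
Product: 11 3-O-(tert-butyldimethylsilyl) derivative of the target's methyl ester, via 4-O-coumaroyl 5-O-acryloyl monoarylated ester 9 (not isolated), via 4-O-acryloyl 5-O-coumaroyl monoarylated ester 10 (not isolated)
Conditions: 8 (2.4 equiv), Pd(OAc)2 (10 mol%), Bu4NCl (2 equiv), NaHCO3 (5 equiv), DMF, 60–70 °C, Ar
Reagents that add atoms: none
Why: Pd(OAc)2 is reduced in the flask to zerovalent palladium, which is kept active by Bu4NCl and inserts into the C–I bond of 8; the arylpalladium iodide adds syn across an acrylate C=C with the aryl group on the terminal CH2 carbon and palladium on the α-carbon, and after bond rotation syn β-hydride elimination releases the (E)-cinnamate while NaHCO3 takes up HI and regenerates zerovalent palladium. This is the Mizoroki–Heck reaction under ligand-free Jeffery conditions, the known way from acrylate esters and 4-iodophenol to 4-hydroxycinnamates, run here twice on one substrate by way of the monoarylated esters 9 and 10. No ring is closed and no stereocentre is created; only the two olefin geometries are set, and the four ring stereocentres are spectators. The step needs terminal regioselectivity and E geometry, which come from the polarisation of the acrylate (aryl to the electron-poor β-carbon) and from the lower-energy transoid arrangement of aryl and ester in the β-hydride elimination. It also needs both acyl groups to stay where they are: the silyl ether on O3 removes the only hydroxyl that is cis-vicinal to an acyloxy group, the C1 hydroxyl lies on the ring face opposite O5, and hydrogencarbonate is too weak a base to open esters or to convert the phenol largely into phenoxide. The trans-diequatorial acrylates on O4 and O5 are far enough apart to react as independent acrylates, and a small excess of 8 at moderate temperature limits a second arylation of a cinnamate β-carbon.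

Step 6
Reactants: 11 3-O-(tert-butyldimethylsilyl) derivative of the target's methyl ester
Product: 13 the target, via its methyl ester 12 (not isolated)
Conditions: 2 M aq. HCl–THF (1:3), rt → 35 °C
Reagents that add atoms: water, O
Why: Acid-catalysed desilylation followed by acid-catalysed acyl–oxygen hydrolysis of the methyl ester should free O3 and the carboxyl in one operation, because the unconjugated methyl ester is attacked by water faster than the two conjugated, electron-rich cinnamates on hindered secondary ring oxygens, acyl migration from O4 to the freed O3 is slow in acid, and the acylated O5 rules out relactonisation.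

Compound list
1 | (−)-quinic acid, (1S,3R,4S,5R)-1,3,4,5-tetrahydroxycyclohexane-1-carboxylic acid (1-OH, 3-OH, 4-OH on one ring face; 5-OH and CO2H on the other) | O[C@@H]1[C@H](O)C[C@@](O)(C(=O)O)C[C@H]1O | starting material
2 | quinide, the 1,5-lactone of quinic acid (carboxyl esterified by O5; 1-, 3- and 4-OH free; ring configuration of 1) | O[C@@H]1[C@H](O)C[C@]2(O)C[C@H]1OC2=O | intermediate
3 | 3-O-(tert-butyldimethylsilyl)quinide (silyl ether on O3; 1- and 4-OH free) | O[C@@H]1[C@H](O[Si](C)(C)C(C)(C)C)C[C@]2(O)C[C@H]1OC2=O | intermediate
4 | methyl 3-O-(tert-butyldimethylsilyl)quinate (1-, 4- and 5-OH free; ring configuration of 1) | O[C@@H]1[C@H](O[Si](C)(C)C(C)(C)C)C[C@@](O)(C(=O)OC)C[C@H]1O | intermediate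
5 | acryloyl chloride | C=CC(=O)Cl | starting material
6 | methyl 5-O-acryloyl-3-O-(tert-butyldimethylsilyl)quinate (4-OH and 1-OH free) | O[C@@H]1[C@H](O[Si](C)(C)C(C)(C)C)C[C@@](O)(C(=O)OC)C[C@H]1OC(=O)C=C | intermediate
7 | methyl 4,5-di-O-acryloyl-3-O-(tert-butyldimethylsilyl)quinate (1-OH free) | C=CC(=O)O[C@@H]1[C@H](O[Si](C)(C)C(C)(C)C)C[C@@](O)(C(=O)OC)C[C@H]1OC(=O)C=C | intermediate
8 | 4-iodophenol | Oc1ccc(I)cc1 | starting material
9 | methyl 5-O-acryloyl-4-O-[(E)-4-hydroxycinnamoyl]-3-O-(tert-butyldimethylsilyl)quinate | O=C(/C=C/c1ccc(O)cc1)O[C@@H]2[C@H](O[Si](C)(C)C(C)(C)C)C[C@@](O)(C(=O)OC)C[C@H]2OC(=O)C=C | intermediate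
10 | methyl 4-O-acryloyl-5-O-[(E)-4-hydroxycinnamoyl]-3-O-(tert-butyldimethylsilyl)quinate | C=CC(=O)O[C@@H]1[C@H](O[Si](C)(C)C(C)(C)C)C[C@@](O)(C(=O)OC)C[C@H]1OC(=O)/C=C/c1ccc(O)cc1 | intermediate
11 | 3-O-(tert-butyldimethylsilyl) derivative of the target's methyl ester | O=C(/C=C/c1ccc(O)cc1)O[C@@H]2[C@H](O[Si](C)(C)C(C)(C)C)C[C@@](O)(C(=O)OC)C[C@H]2OC(=O)/C=C/c1ccc(O)cc1 | intermediate
12 | methyl ester of the target (1-OH and 3-OH free) | O=C(/C=C/c1ccc(O)cc1)O[C@@H]2[C@H](O)C[C@@](O)(C(=O)OC)C[C@H]2OC(=O)/C=C/c1ccc(O)cc1 | intermediate
13 | target (both olefins E; ring configuration of 1) | O=C(/C=C/c1ccc(O)cc1)O[C@@H]1[C@H](O)C[C@@](O)(C(=O)O)C[C@H]1OC(=O)/C=C/c1ccc(O)cc1 | target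

Total step count: 6. Longest linear sequence: 6 steps (1 → 13).

Steps most likely to fail

Step 5. The second arylation may stall if the catalyst aggregates to inactive palladium metal, or the acrylates may oligomerise on heating before they are arylated. The fallback sets out from 7 and builds the cinnamates by olefin cross-metathesis instead. Treating 7 with 4-acetoxystyrene (5 equiv) and the second-generation Hoveyda–Grubbs catalyst in CH2Cl2 at 40 °C should give the 3-O-(tert-butyldimethylsilyl) derivative of the target's methyl ester with both phenols as acetates, F1, since acrylate–styrene cross-metathesis is E-selective. The aqueous HCl–THF treatment of step 6, which also hydrolyses the two aryl acetates, then takes F1 to 13, where the fallback rejoins the route.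

Step 6. Hydrolysis of the hindered methyl ester may be so slow that water begins to cleave the cinnamate esters, or an acyl group may drift to O3 once the silyl ether is gone. The fallback sets out from 11 and removes the methyl group by substitution at carbon, not by attack at the carbonyl. LiI in EtOAc at reflux followed by acidic work-up should give the 3-O-(tert-butyldimethylsilyl) derivative of the target, F2, because iodide attacks only the methyl carbon and leaves the secondary cinnamates alone. HF·pyridine in THF at 0 °C → rt then removes the silyl ether under non-hydrolytic acidic conditions and the fallback comes back at 13.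

Step 3. Lactone and hydroxy ester equilibrate, so opening may stay incomplete, and longer exposure to alkoxide lets the silyl group wander from O3 to O4. The fallback sets out from 3 and opens the lactone irreversibly. LiOH (1.1 equiv) in THF–water at 0 °C for a short time, then careful acidification to about pH 4 in the cold, should give 3-O-(tert-butyldimethylsilyl)quinic acid F3. Esterification with TMSCHN2 in MeOH–toluene at 0 °C under neutral conditions then returns to the route at 4.

Further compounds
F1 | step 5 | 3-O-(tert-butyldimethylsilyl) derivative of the target's methyl ester with both phenols as acetates | CC(=O)Oc1ccc(/C=C/C(=O)O[C@@H]2[C@H](O[Si](C)(C)C(C)(C)C)C[C@@](O)(C(=O)OC)C[C@H]2OC(=O)/C=C/c2ccc(OC(C)=O)cc2)cc1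
F2 | step 6 | 3-O-(tert-butyldimethylsilyl) derivative of the target | O=C(/C=C/c1ccc(O)cc1)O[C@@H]2[C@H](O[Si](C)(C)C(C)(C)C)C[C@@](O)(C(=O)O)C[C@H]2OC(=O)/C=C/c1ccc(O)cc1
F3 | step 3 | 3-O-(tert-butyldimethylsilyl)quinic acid | O[C@@H]1[C@H](O[Si](C)(C)C(C)(C)C)C[C@@](O)(C(=O)O)C[C@H]1O
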